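Carbons are numbered C1–C22 in the order in which they occur along the SMILES string of the target; compounds are numbered 1–24 as in the steps.

## Analysis of the target

- C1–C3 are the isopropenyl group on C4; C5 is a CH2; C6 and C11 are quaternary; C7 and C10 are the ketones; C8 is a bridgehead CH; C9 and C12 are CH2; C13=C15 is the ring alkene with methyl C14; C16 is the benzylic CH; C17–C22 are the arene, with OH on C18 and C21.
- The molecule is pentacyclic. Ring A is the cyclohexane-1,4-dione C6–C7–C8–C9–C10–C11, bridged across C6/C8 by C5–C4 into a bicyclo[3.2.1]octane. Ring B is the cyclohexene C6–C11–C12–C13=C15–C16. The hydroquinone spans C16 and C11 and closes the five-membered ring C6–C11–C22–C17–C16.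
- There are five stereocentres (C4, C6, C8, C11, C16). C8 is tied to C6 by the bridge and C16 to C11 by the arene, so three relationships are free: the isopropenyl group is exo (syn to the one-carbon bridge C7); across C6–C11 the carbons C5 and C22 are antiperiplanar (C7 lies on the arene side); and the absolute configuration.
- C6 and C11 are vicinal all-carbon quaternary centres at the core of the cage. This is the main difficulty.
- Sensitive groups are the air-sensitive hydroquinone, the 1,4-dione (C10 enolisable at C9; C7 not enolisable) and two alkenes, which exclude hydrogenation and strong electrophiles late in the route.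
- The strategy rests on the arene ring C17–C22 being attached only through C17 and C22, whose anchors C16 and C11 are 1,3-related across C6. Removing the arene leaves two ethynyl groups held cis on ring B (a hepta-1,6-diyne) and a two-carbon unit C19–C20.

## Retrosynthetic reasoning

**24 to 23.** The two phenolic C–O bonds are traced back to C–B bonds. Boron is inert in a metal-mediated cycloaddition and is converted to OH under mild oxidation, so no aryl ether has to be cleaved next to the isopropenyl group and the dione.

**23 to 21 and 22.** The bonds C17–C22, C18–C19 and C20–C21 are cut. This removes the benzene ring and the five-membered ring together and creates no stereocentre. The forward reaction joins the 1,6-diyne 21, whose termini carry the boryl groups, with acetylene 22 in a [2+2+2] cycloaddition, so the oxygens land on C18 and C21 by construction.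

**21 to 20.** The two C(sp)–B bonds are cut. A base-free dehydrogenative borylation is required because the C10 ketone is enolisable.

**20 to 16 and 17.** The C11–C22 bond is cut; C11 is α to C10, so it is made by electrophilic alkynylation of the C10 enolate with the ethynyl-transfer reagent 17. It is placed after the bicyclo[3.2.1]octane is closed. In an unbridged cis-fused bicycle the electrophile would enter cis to C5, whereas in the bridged enolate the C5–C4 bridge covers that face and forces C22 anti to C5. The competing α-carbon C9 is handled by passing through the thermodynamic enol silane 16.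

**16 to 15 to 14.** These are functional-group changes: enol silane from the dione 15, and the dione from the ketal 14. The C10 ketal is kept until the bridge exists because it directs the previous steps to C7.

**14 to 13 to 12.** The C4–C8 bond is cut. C8 is the only α-carbon of C7 that can become nucleophilic, and C4 is the terminus of an allyl unit whose other end becomes the isopropenyl CH2. A concerted ene closure of a prenyl group was considered and rejected: it must deliver the allylic hydrogen to C9 and therefore puts the isopropenyl group endo, the wrong epimer at C4. A palladium π-allyl closure has no such constraint. The C8 enolate is stored as enol silane 13, obtained by conjugate hydrosilylation of the enone 12.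

**12 to 10 and 8.** The C5–C6 bond is cut. The enone double bond C8=C9 of 10 blocks C8, so deprotonation can only occur at C6. An α-alkylated enone would be a poor dienophile, so the side chain is added after the cycloaddition.

**10 to 9 and 5.** The bonds C6–C16 and C11–C12 are cut (Diels–Alder). One enone double bond of the symmetrical quinone monoketal 9 reacts with the dienyne 5. This builds ring B, sets C16 relative to C6, carries the first alkyne, and is the point at which absolute configuration is introduced.

**5 to 3 and 4; 3 to 1 and 2; 8 to 7 to 6.** Two stereoretentive cross-couplings assemble the (E)-dienyne. The C5 side-chain reagent comes from a vinyl epoxide by allylic opening and carbonate formation.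

## Alternatives that were turned down

**Alternative 1:** Ring A is disconnected at C9–C10.
- Forward step: aldehyde A1 (formyl C10 on C11, exocyclic methylene C9 on a spiro-cyclopentanone) is reduced with SmI2 (divalent samarium). The ketyl adds to C9, and protonation at C8 gives carbinol A2, which still needs oxidation and two O-demethylations.
- For it: the radical addition is polarity-matched and this type of closure is well established. On reliability of the key bond formation it is stronger than the chosen route.
- Against it: the formyl group sits on quaternary C11 next to quaternary C6. The enone is reduced more easily than the aldehyde, so the order of electron transfer is not assured. A1 already demands the indane, both quaternary centres and C4. Cleaving two aryl methyl ethers beside an isopropenyl group and a 1,4-dione is unattractive.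
- Comparison: the chosen strategy makes the arene and the five-membered ring together and unveils the oxygens from boron.

**Alternative 2:** Ring B is disconnected at C13=C15.
- Forward step: diene A3 (vinyl on C16, methallyl on C11, isopropenyl masked as acetyl) is closed with a second-generation Hoveyda–Grubbs catalyst to A4, with loss of ethylene.
- For it: the two alkenes are held cis on a rigid indane and metathesis tolerates ketones. The outcome of the key step is more predictable than that of the chosen one.
- Against it: the 1,1-disubstituted alkene next to quaternary C11 is slow to react. The isopropenyl group must be masked, and later one of three ketones must be methylenated selectively. The benzylic C16 stereocentre, the C6/C11 pair and the bicyclooctane still have to be built on an arene scaffold.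
- Comparison: the chosen route makes ring B early by a Diels–Alder reaction that sets C16 against C6 in one step.

**Alternative 3:** Ring A is disconnected at C8–C9.
- Forward step: diketone A5 (spiro-cyclopentanone, acetyl on C11) is converted to its bis-enolate and oxidised with Fe(acac)3 (trivalent iron) or CuCl2 (divalent copper) to A6, the bis(methyl ether) of the target.
- For it: both enolisation sites are unambiguous, and one step gives the 1,4-dione and the bicyclo[3.2.1]octane at the right oxidation level. In directness of the skeleton-forming step it is at least as strong as the chosen route.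
- Against it: open-shell or organocopper intermediates are generated beside the isopropenyl group. The strained intramolecular coupling must beat dimerisation and α-halogenation. A5 again presupposes the congested indane, and two methyl ethers must be cleaved at the end.
- Comparison: the chosen strategy offers a redox-neutral, closed-shell key step and a free hydroquinone without deprotection.

Key step: step 13

Assumption (remark on the chemistry): the facial sense of the BINOL–titanium Diels–Alder catalyst on dienophile 9 is not predicted here; (S)-BINOL is written, and (R)-BINOL would be used if it is the ligand that gives adduct 10 as drawn.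

## Route

Step 1
Reactants: 1 ethynyltrimethylsilane; 2 (E)-1,2-dichloroethene
Product: 3 (E)-(4-chlorobut-3-en-1-yn-1-yl)trimethylsilane
Conditions: Pd(PPh3)4 (5 mol %), CuI (10 mol %), n-BuNH2, Et2O, 25 °C; 2 in fivefold excess
Reagents that add atoms: none
Why: Sonogashira coupling of a terminal alkyne with a vinyl chloride; the excess of 2 limits reaction to one C–Cl bond, and oxidative addition and reductive elimination retain the (E)-geometry.

Step 2
Reactants: 3 (E)-(4-chlorobut-3-en-1-yn-1-yl)trimethylsilane; 4 isopropenylmagnesium bromide
Product: 5 (E)-trimethyl(5-methylhexa-3,5-dien-1-yn-1-yl)silane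
Conditions: Pd(PPh3)4 (5 mol %), THF, 0 → 25 °C
Reagents that add atoms: none
Why: Kumada coupling; the conjugated alkyne activates the vinyl chloride toward oxidative addition and the coupling is stereoretentive, giving the (E)-dienyne C12=C13(C14)–C15=C16–C17≡C18.

Step 3
Reactants: 6 2-methyl-2-vinyloxirane
Product: 7 (E)-4-chloro-2-methylbut-2-en-1-ol
Conditions: TiCl4, CH2Cl2, −85 °C; then H2O
Reagents that add atoms: titanium tetrachloride, Cl[Ti](Cl)(Cl)Cl
Why: Lewis-acid opening of a vinyl epoxide with allylic transposition (SN2′); chloride is delivered to the vinyl terminus and the (E)-alkene is the established outcome for this epoxide. The carbons map as C5 (CH2Cl), C4, C2, C3 (methyl) and C1 (CH2OH).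

Step 4
Reactants: 7 (E)-4-chloro-2-methylbut-2-en-1-ol
Product: 8 tert-butyl (E)-4-chloro-2-methylbut-2-en-1-yl carbonate
Conditions: Boc2O, DMAP (5 mol %), CH2Cl2, 0 → 25 °C
Reagents that add atoms: di-tert-butyl dicarbonate, CC(C)(C)OC(=O)OC(=O)OC(C)(C)C
Why: DMAP-catalysed O-acylation. The hindered tert-butyl carbonate should survive an enolate and a hydride reagent, yet is ionised by zerovalent palladium with release of tert-butoxide.

Step 5
Reactants: 9 4,4-dimethoxycyclohexa-2,5-dien-1-one; 5 (E)-trimethyl(5-methylhexa-3,5-dien-1-yn-1-yl)silane
Product: 10 (4aR,8S,8aS)-4,4-dimethoxy-6-methyl-8-[(trimethylsilyl)ethynyl]-4a,5,8,8a-tetrahydronaphthalen-1(4H)-one (cis-fused; alkynyl group on C16 cis to the C6–C7 bond)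
Conditions: catalyst from (S)-BINOL and TiCl2(Oi-Pr)2 (1:1, tetravalent titanium, 10 mol %), 4 Å MS, CH2Cl2, 0 → 25 °C
Reagents that add atoms: none
Why: Lewis-acid-catalysed Diels–Alder reaction of a quinone monoketal, for which chiral titanium–BINOL catalysis is established. The diene terminus C12 (remote from the alkynyl group and next to the methyl-bearing carbon) bonds to the β-carbon C11 and C16 to the α-carbon C6; the endo transition state puts the alkynyl group cis to the C7 carbonyl and suprafacial addition gives the cis ring fusion. The catalyst-shielded enone face fixes the absolute configuration at C6 and C16 (C11 is re-set in step 11).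

Step 6
Reactants: 10 Diels–Alder adduct; 8 tert-butyl (E)-4-chloro-2-methylbut-2-en-1-yl carbonate
Product: 12 C6-alkylated enone (10 carrying on C6 the (E)-4-[(tert-butoxycarbonyl)oxy]-3-methylbut-2-en-1-yl chain cis to H11 and trans to the alkynyl group), via lithium dienolate 11 (not isolated)
Conditions: LDA, THF–DMPU, −78 °C; then 8, Bu4NI (10 mol %), −78 → −10 °C
Reagents that add atoms: none
Why: Kinetic deprotonation can only occur at C6 (C8 and C9 are vinylic, C10 is a ketal), and the cross-conjugated enolate is C-alkylated at the primary allylic carbon (enolate alkylation, SN2). The electrophile enters on the convex face of the cis-fused bicycle, the face of H11 and opposite to the alkynyl group, so C5 ends up cis to H11 and trans to the alkyne.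

Step 7
Reactants: 12 C6-alkylated enone
Product: 13 dimethylphenylsilyl enol ether (C7–OSiMe2Ph, C7=C8; C9 now CH2)
Conditions: [(Ph3P)CuH]6 (3 mol %, monovalent copper), PhMe2SiH (1.5 equiv), toluene, 25 °C
Reagents that add atoms: dimethylphenylsilane, C[SiH](C)c1ccccc1
Why: Copper hydride-catalysed conjugate hydrosilylation of the enone; hydride adds to C9 and the copper enolate is silylated. The isolated alkenes, the alkyne and the carbonate should be untouched, and the C7=C8 enolate is stored in base-free form.

Step 8
Reactants: 13 dimethylphenylsilyl enol ether
Product: 14 bridged tricyclic ketone (C4–C8 bond formed; isopropenyl on C4 exo, syn to C7; C10 dimethyl ketal; H11 cis to C5; (trimethylsilyl)ethynyl on C16)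
Conditions: Pd2(dba)3·CHCl3 (2.5 mol %, zerovalent palladium), dppe (6 mol %), THF, 25 → 60 °C
Reagents that add atoms: none
Why: Palladium-catalysed intramolecular allylic alkylation of a silyl enol ether by an allylic carbonate (Tsuji–Trost type). Ionisation gives the π-allyl complex C4–C2–C1, CO2 and tert-butoxide, which desilylates the enol ether; C8 then attacks the allyl terminus C4 (5-exo, across the 1,3-diaxial positions of ring A), leaving C2=C1 as the isopropenyl group. C8 is fixed by the bridge; at C4 the bulky 2-methylallyl–palladium unit should point away from ring A and the axial methoxy group on C10, which places the isopropenyl group exo.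

Step 9
Reactants: 14 bridged tricyclic ketone
Product: 15 tricyclic 7,10-dione (H11 drawn as formed in step 5; (trimethylsilyl)ethynyl on C16)
Conditions: PPTS (0.2 equiv), acetone–H2O (10:1), 40 °C
Reagents that add atoms: water, O
Why: Acid-catalysed hydrolysis of the dimethyl ketal under conditions that spare the alkenes and the silylalkyne. C7 cannot enolise (C6 quaternary, C8 bridgehead), and epimerisation at C11 is irrelevant because C11 becomes trigonal in step 10.

Step 10
Reactants: 15 tricyclic 7,10-dione
Product: 16 C10 trimethylsilyl enol ether (C10=C11)
Conditions: Me3SiCl, NaI, Et3N, MeCN, 25 → 40 °C; pentane extraction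
Reagents that add atoms: chlorotrimethylsilane, C[Si](C)(C)Cl
Why: Silyl enol ether formation under equilibrating conditions (Me3SiI formed in situ), which favour the tetrasubstituted C10=C11 isomer over the C9=C10 isomer; only the C10 ketone can react. This stores the C11 enolate and removes the competition from C9.

Step 11
Reactants: 16 C10 trimethylsilyl enol ether; 17 1-[(trimethylsilyl)ethynyl]-1,2-benziodoxol-3(1H)-one
Product: 20 C11,C16-diethynyl tricyclic dione (C22 on C11 trans to C5 and cis to the C16 alkyne), via tetrabutylammonium enolate 18 (not isolated), via monosilylated diyne 19 (not isolated)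
Conditions: 17 (1.3 equiv), Bu4NF (3.5 equiv, 1 M in THF), THF, −78 → 0 °C
Reagents that add atoms: none
Why: Electrophilic α-ethynylation of a ketone enolate with an ethynylbenziodoxolone: fluoride releases enolate 18 from 16 and the ethynyl-iodane from 17; C11 adds to the β-alkyne carbon, loss of 2-iodobenzoate gives an alkylidene carbene and a 1,2-hydrogen shift gives the alkyne. The reagent approaches the exo face of the bicyclo[3.2.1]octane enolate (syn to C7, axial on ring A) because the endo face is covered by the C5–C4 bridge, so C22 ends up trans to C5 and cis to the C16 alkyne. Excess fluoride removes the remaining alkynyl silyl group of 19.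

Step 12
Reactants: 20 C11,C16-diethynyl tricyclic dione
Product: 21 C11,C16-bis[(4,4,5,5-tetramethyl-1,3,2-dioxaborolan-2-yl)ethynyl] tricyclic dione
Conditions: pinacolborane (2.4 equiv), iridium pincer complex (SiNN)Ir(cyclooctene) (1 mol %, monovalent iridium; SiNN = silyl–amido–quinoline ligand [2-(i-Pr2Si)-4-MeC6H3]N(8-quinolyl)), C6H6, 25 °C
Reagents that add atoms: pinacolborane, B1OC(C)(C)C(C)(C)O1
Why: Iridium-catalysed dehydrogenative borylation of terminal alkynes, which runs without base and releases H2. The C(sp)–H bonds should react much faster than the two hindered ketones are hydroborated, and the C10 ketone is not enolised.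

Step 13
Reactants: 21 bis(borylethynyl) tricyclic dione; 22 acetylene
Product: 23 pentacycle with pinacolboryl groups on C18 and C21
Conditions: CpCo(CO)2 (20 mol %, monovalent cobalt), 22 (1 atm, continuous stream), toluene, hν (visible), 100 °C, 21 added over 6 h
Reagents that add atoms: none
Why: Loss of CO from CpCo(CO)2 gives a CpCo fragment that binds both alkynes of 21 and couples them oxidatively to a cobaltacyclopentadiene (trivalent cobalt); this forms C17–C22 and with it the five-membered carbocycle C6–C11–C22–C17–C16. Acetylene 22 then coordinates and inserts, and reductive elimination forms C18–C19 and C20–C21 and releases the benzene ring. The closest known reaction type is the metal-catalysed [2+2+2] cyclotrimerisation of hepta-1,6-diynes with monoalkynes, which tolerates alkynylboronates. The five-membered ring closes by intramolecular oxidative coupling of the tethered diyne (each alkyne joined exo to the tether); the six-membered ring closes by assembly of the three alkyne units on cobalt. No stereocentre is formed, and C6, C11 and C16 are not touched. The step needs chemoselectivity for cross-cyclisation over acetylene homotrimerisation and diyne oligomerisation: the two alkynes are held cis-1,3-diaxial on ring B by the quaternary carbons C6 and C11, and slow addition of 21 into acetylene-saturated solution keeps its concentration low. The alkenes and ketones are poorer ligands than the alkynes and should stay spectators. The boryl groups sit on the carbons α to cobalt and therefore end up on C18 and C21.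

Step 14
Reactants: 23 bis(pinacolboryl) pentacycle
Product: 24 CNP0287617.1 (target hydroquinone)
Conditions: NaBO3·4H2O (6 equiv), THF–H2O (1:1), 25 °C; then aq. Na2S2O4 wash
Reagents that add atoms: sodium perborate, [Na+].[Na+].O[B-]1(O)OO[B-](O)(O)OO1
Why: Oxidation of arylboronic esters: hydroperoxide adds to boron, the aryl group migrates to oxygen and hydrolysis gives the phenol. Both C–B bonds react, and ketones and alkenes are inert to perborate at room temperature. The dithionite wash returns any quinone formed by air oxidation to the hydroquinone.

## Compound list

1 | ethynyltrimethylsilane | C#C[Si](C)(C)C | starting material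
2 | (E)-1,2-dichloroethene | Cl/C=C/Cl | starting material
3 | (E)-(4-chlorobut-3-en-1-yn-1-yl)trimethylsilane | Cl/C=C/C#C[Si](C)(C)C | intermediate
4 | isopropenylmagnesium bromide | CC(=C)[Mg]Br | starting material
5 | (E)-trimethyl(5-methylhexa-3,5-dien-1-yn-1-yl)silane | C=C(C)/C=C/C#C[Si](C)(C)C | intermediate
6 | 2-methyl-2-vinyloxirane (racemic) | CC1(C=C)CO1 | starting material
7 | (E)-4-chloro-2-methylbut-2-en-1-ol | ClC/C=C(\C)CO | intermediate
8 | tert-butyl (E)-4-chloro-2-methylbut-2-en-1-yl carbonate | ClC/C=C(\C)COC(=O)OC(C)(C)C | intermediate
9 | 4,4-dimethoxycyclohexa-2,5-dien-1-one | COC1(OC)C=CC(=O)C=C1 | starting material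
10 | (4aR,8S,8aS)-4,4-dimethoxy-6-methyl-8-[(trimethylsilyl)ethynyl]-4a,5,8,8a-tetrahydronaphthalen-1(4H)-one | O=C1C=CC(OC)(OC)[C@@H]2CC(C)=C[C@H](C#C[Si](C)(C)C)[C@H]12 | intermediate
11 | lithium dienolate of 10 (C7–OLi, C6=C7) | [Li+].[O-]C1=C2[C@@H](C#C[Si](C)(C)C)C=C(C)C[C@H]2C(OC)(OC)C=C1 | intermediate (not isolated)
12 | C6-alkylated enone (side chain on C6 cis to H11, trans to alkynyl) | CC(C)(C)OC(=O)OC/C(C)=C/C[C@@]12C(=O)C=CC(OC)(OC)[C@@H]1CC(C)=C[C@@H]2C#C[Si](C)(C)C | intermediate
13 | dimethylphenylsilyl enol ether (C7=C8) | CC(C)(C)OC(=O)OC/C(C)=C/C[C@@]12C(O[Si](C)(C)c3ccccc3)=CCC(OC)(OC)[C@@H]1CC(C)=C[C@@H]2C#C[Si](C)(C)C | intermediate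
14 | bridged tricyclic ketone, C10 dimethyl ketal, exo-isopropenyl on C4 | C=C(C)[C@H]1C[C@@]23C(=O)[C@@H]1CC(OC)(OC)[C@@H]2CC(C)=C[C@@H]3C#C[Si](C)(C)C | intermediate
15 | tricyclic 7,10-dione | C=C(C)[C@H]1C[C@@]23C(=O)[C@@H]1CC(=O)[C@@H]2CC(C)=C[C@@H]3C#C[Si](C)(C)C | intermediate
16 | C10 trimethylsilyl enol ether (C10=C11) | C=C(C)[C@H]1C[C@@]23C(=O)[C@@H]1CC(O[Si](C)(C)C)=C2CC(C)=C[C@@H]3C#C[Si](C)(C)C | intermediate
17 | 1-[(trimethylsilyl)ethynyl]-1,2-benziodoxol-3(1H)-one | C[Si](C)(C)C#CI1OC(=O)c2ccccc12 | starting material
18 | tetrabutylammonium C10 enolate | C=C(C)[C@H]1C[C@@]23C(=O)[C@@H]1CC([O-])=C2CC(C)=C[C@@H]3C#C[Si](C)(C)C.CCCC[N+](CCCC)(CCCC)CCCC | intermediate (not isolated)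
19 | C11-ethynyl dione with (trimethylsilyl)ethynyl on C16 | C=C(C)[C@H]1C[C@@]23C(=O)[C@@H]1CC(=O)[C@@]2(C#C)CC(C)=C[C@@H]3C#C[Si](C)(C)C | intermediate (not isolated)
20 | C11,C16-diethynyl tricyclic dione | C=C(C)[C@H]1C[C@@]23C(=O)[C@@H]1CC(=O)[C@@]2(C#C)CC(C)=C[C@@H]3C#C | intermediate
21 | C11,C16-bis[(pinacolboryl)ethynyl] tricyclic dione | C=C(C)[C@H]1C[C@@]23C(=O)[C@@H]1CC(=O)[C@@]2(C#CB4OC(C)(C)C(C)(C)O4)CC(C)=C[C@@H]3C#CB5OC(C)(C)C(C)(C)O5 | intermediate
22 | acetylene | C#C | starting material
23 | pentacycle with pinacolboryl groups on C18 and C21 | C=C(C)[C@H]1C[C@@]23C(=O)[C@@H]1CC(=O)[C@@]21CC(C)=C[C@@H]3c2c(B4OC(C)(C)C(C)(C)O4)ccc(B5OC(C)(C)C(C)(C)O5)c21 | intermediate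
24 | CNP0287617.1 | C=C(C)[C@H]1C[C@@]23C(=O)[C@@H]1CC(=O)[C@@]21CC(C)=C[C@@H]3c2c(O)ccc(O)c21 | target

## Step count and least certain steps

Total step count: 14. Longest linear sequence: 12 steps (steps 1, 2 and 5–14).

**Step 13 (key step).** Oxidative coupling may be slow because both alkyne termini carry boryl groups, and acetylene homotrimerisation may consume the catalyst first. The fallback sets out from 21 and returns at 23. The 2π partner is changed to an alkene, which cannot trimerise: 21 is cyclised with ethylene (1 atm) under [Rh(cod)2]BF4/BINAP (monovalent rhodium) to the 19,20-dihydro compound, cyclohexa-1,3-diene F1, which is dehydrogenated with DDQ to 23.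

**Step 11.** Proton transfer between the released enolate and ketone already formed may erode the regiochemistry, leading to ethynylation at C9 and over-alkynylation; bond formation at the congested C11 may also be slow.

**Step 12.** The metal hydride intermediates of the catalytic cycle may hydroborate the ketones. The fallback sets out from 20 and returns at 24. The borane is changed to the non-reducing 1,8-naphthalenediaminatoborane, HB(dan), with Zn(OTf)2/pyridine (divalent zinc), giving the bis[B(dan)]diyne F2. Cyclotrimerisation with 22 as in step 13 gives the bis[B(dan)]arene F3. Aqueous HCl in THF releases the boronic acid, and oxidation as in step 14 gives 24.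

**Step 8.** The enolate may attack the distal allyl terminus (seven-membered ring), the π-allyl complex may undergo β-hydride elimination, or exo selectivity at C4 may be insufficient. The fallback sets out from 10 and returns at 14, and closes the ring by an enolate SN2′ displacement without palladium. The reagent (E)-1,4-dichloro-2-methylbut-2-ene F4 is made from 7 with MsCl/LiCl. Alkylation of 10 (LDA) with F4 should occur at its faster, γ,γ-disubstituted allylic terminus and gives the allylic chloride enone F5. Hydrosilylation as in step 7 gives the silyl enol ether F6. Anhydrous benzyltrimethylammonium fluoride then releases the enolate, which displaces chloride in a 5-exo SN2′ closure to 14.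

**Step 5.** Cycloaddition of the weakly activated dienyne may be slow and facial discrimination by the catalyst incomplete. The fallback sets out from 9 and 5 and returns at 10. The cycloaddition is run thermally (toluene, 80 °C) to the racemate, and 10 is separated from its enantiomer F7 by preparative chromatography on a chiral stationary phase.

## Further compounds

F1 | step 13 | 19,20-dihydro derivative of 23 (cyclohexa-1,3-diene) | C=C(C)[C@H]1C[C@@]23C(=O)[C@@H]1CC(=O)[C@@]21CC(C)=C[C@@H]3C2=C(B4OC(C)(C)C(C)(C)O4)CCC(B5OC(C)(C)C(C)(C)O5)=C21
F2 | step 12 | C11,C16-bis[(naphtho[1,8-de][1,3,2]diazaborinin-2-yl)ethynyl] tricyclic dione | C=C(C)[C@H]1C[C@@]23C(=O)[C@@H]1CC(=O)[C@@]2(C#CB4Nc5cccc6cccc(N4)c56)CC(C)=C[C@@H]3C#CB4Nc5cccc6cccc(N4)c56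
F3 | step 12 | pentacycle with B(dan) groups on C18 and C21 | C=C(C)[C@H]1C[C@@]23C(=O)[C@@H]1CC(=O)[C@@]21CC(C)=C[C@@H]3c2c(B4Nc5cccc6cccc(N4)c56)ccc(B4Nc5cccc6cccc(N4)c56)c21
F4 | step 8 | (E)-1,4-dichloro-2-methylbut-2-ene | ClC/C=C(\C)CCl
F5 | step 8 | C6-[(E)-4-chloro-3-methylbut-2-en-1-yl] enone | ClC/C(C)=C/C[C@@]12C(=O)C=CC(OC)(OC)[C@@H]1CC(C)=C[C@@H]2C#C[Si](C)(C)C
F6 | step 8 | dimethylphenylsilyl enol ether of the allylic chloride | ClC/C(C)=C/C[C@@]12C(O[Si](C)(C)c3ccccc3)=CCC(OC)(OC)[C@@H]1CC(C)=C[C@@H]2C#C[Si](C)(C)C
F7 | step 5 | (4aS,8R,8aR)-enantiomer of 10 | O=C1C=CC(OC)(OC)[C@H]2CC(C)=C[C@@H](C#C[Si](C)(C)C)[C@@H]12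
A1 | alternative 1 | C11-formyl spiro(α-methylenecyclopentanone) indane, bis(methyl ether) | C=C(C)[C@H]1C[C@@]2(C(=O)C1=C)[C@@]1(C=O)CC(C)=C[C@@H]2c2c(OC)ccc(OC)c21
A2 | alternative 1 | C10 carbinol of the target bis(methyl ether) | C=C(C)[C@H]1C[C@@]23C(=O)[C@@H]1C[C@H](O)[C@@]21CC(C)=C[C@@H]3c2c(OC)ccc(OC)c21
A3 | alternative 2 | C16-vinyl, C11-methallyl tetracyclic trione, bis(methyl ether) | CC(=O)[C@H]1C[C@@]23C(=O)[C@@H]1CC(=O)[C@]2(CC(C)=C)c1c(OC)ccc(OC)c1[C@H]3C=C
A4 | alternative 2 | pentacyclic methyl ketone, bis(methyl ether) | CC(=O)[C@H]1C[C@@]23C(=O)[C@@H]1CC(=O)[C@@]21CC(C)=C[C@@H]3c2c(OC)ccc(OC)c21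
A5 | alternative 3 | C11-acetyl spiro-cyclopentanone indane, bis(methyl ether) | C=C(C)[C@H]1C[C@@]2(C(=O)C1)[C@@]1(C(C)=O)CC(C)=C[C@@H]2c2c(OC)ccc(OC)c21
A6 | alternative 3 | target bis(methyl ether) | C=C(C)[C@H]1C[C@@]23C(=O)[C@@H]1CC(=O)[C@@]21CC(C)=C[C@@H]3c2c(OC)ccc(OC)c21
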